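**Plan**

1. Retrosynthesis: after removal of the tertiary silyl ether and the 7-O-methyl group, ring A is cut at C4a–C5 and C7–C8. This releases C5–C6–C7 as malonyl dichloride and leaves ring C as a 2-phenyl-2,3-dihydropyran-4-one whose side chain is one CH2 longer (the future C8).
2. The pyranone is cut at O1–C8a (6-endo-dig closure of a beta-hydroxy ynone) and at C4–C4a (acetylide plus Weinreb amide), giving a C8 alkyne and a C3 hydroxy ester.
3. Forward: the chain is made (steps 1–2) and joined to the chiral fragment (steps 3–4), ring C is closed (step 5), ring A is annulated onto it (step 6), then methylation and desilylation (steps 7–8).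
4. Enabling feature: ring A is a phloroglucinol whose C8a is the enol-ether carbon of ring C. C4a and the chain CH2 (C8) flank it as the two alpha carbons of a masked ketone, so a malonyl unit can bridge them and aromatise.
5. Stereochemistry: the only stereocentre, C2, comes from ethyl (S)-3-hydroxy-3-phenylpropanoate. Its C–O bond is never broken and the priority order O > Ph > CH2 > H does not change, so (S) is carried through to the (2S)-flavanone.

Key step: step 6

Remark: flavanone numbering (O1, C2, C3, C4, C4a, C5 to C8, C8a) is used for the corresponding atoms of every intermediate; the hydroxy ester is taken as the commercial (S)-enantiomer.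

**Route**

Step 1
Reactants: 1 ethyl hex-5-ynoate
Product: 3 2-methylhept-6-yn-2-ol, via hept-6-yn-2-one 2 (not isolated)
Conditions: MeMgBr (3.5 equiv), THF, 0 °C → rt; aq. NH4Cl
Reagents that add atoms: methylmagnesium bromide, C[Mg]Br
Why: Double Grignard addition to the ester through the methyl ketone gives the tertiary alcohol, the terminal alkyne being at most deprotonated by the surplus reagent and returned on work-up.

Step 2
Reactants: 3 2-methylhept-6-yn-2-ol
Product: 4 tert-butyldimethyl[(2-methylhept-6-yn-2-yl)oxy]silane
Conditions: TBSOTf, 2,6-lutidine, CH2Cl2, 0 °C → rt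
Reagents that add atoms: tert-butyldimethylsilyl trifluoromethanesulfonate, CC(C)(C)[Si](C)(C)OS(=O)(=O)C(F)(F)F
Why: Silylation of a hindered tertiary alcohol with a silyl triflate and a hindered base is standard, and the robust tertiary silyl ether is chosen to last through the organolithium, Lewis acid and acyl chloride steps.

Step 3
Reactants: 5 ethyl (S)-3-hydroxy-3-phenylpropanoate
Product: 6 (S)-3-hydroxy-N-methoxy-N-methyl-3-phenylpropanamide
Conditions: MeNH(OMe)·HCl, i-PrMgCl, THF, −20 → 0 °C
Reagents that add atoms: N,O-dimethylhydroxylamine hydrochloride, CNOC.Cl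
Why: Direct Weinreb aminolysis of the ester by the chloromagnesium amide tolerates the free beta-hydroxyl as its chloromagnesium alkoxide, and at low temperature neither retro-aldol cleavage nor elimination should touch the stereocentre.

Step 4
Reactants: 4 tert-butyldimethyl[(2-methylhept-6-yn-2-yl)oxy]silane, 6 (S)-3-hydroxy-N-methoxy-N-methyl-3-phenylpropanamide
Product: 8 (S)-9-(tert-butyldimethylsilyloxy)-1-hydroxy-9-methyl-1-phenyldec-4-yn-3-one, via lithium acetylide 7 (not isolated)
Conditions: 4 (2.4 equiv), n-BuLi (2.3 equiv), THF, −78 °C; then 6, −78 → −20 °C; aq. NH4Cl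
Reagents that add atoms: none
Why: Weinreb ketone synthesis with a lithium acetylide, in which one equivalent of 7 takes the hydroxyl proton and a second adds to the amide to give a chelated tetrahedral adduct that cannot over-add and releases the ynone on work-up, the carbinol centre being untouched and surplus 4 recoverable.

Step 5
Reactants: 8 (S)-9-(tert-butyldimethylsilyloxy)-1-hydroxy-9-methyl-1-phenyldec-4-yn-3-one
Product: 9 (S)-6-[4-(tert-butyldimethylsilyloxy)-4-methylpentyl]-2-phenyl-2,3-dihydro-4H-pyran-4-one
Conditions: AgOTf (10 mol %), CH2Cl2, rt, dark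
Reagents that add atoms: none
Why: AgOTf-catalysed 6-endo-dig cycloisomerisation of a beta-hydroxy ynone (oxa-Michael sense, the alkyne activated by the carbophilic Lewis acid) is a standard entry to 2,3-dihydropyran-4-ones, and because the hydroxyl oxygen is the nucleophile the C2 configuration is retained.

Step 6
Reactants: 9 (S)-6-[4-(tert-butyldimethylsilyloxy)-4-methylpentyl]-2-phenyl-2,3-dihydro-4H-pyran-4-one, 10 malonyl dichloride
Product: 12 (S)-8-[3-(tert-butyldimethylsilyloxy)-3-methylbutyl]-5,7-dihydroxy-2-phenylchroman-4-one, via mono-acylated acyl chloride 11 (not isolated)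
Conditions: 10 (1.2 equiv, slow addition), 2,6-di-tert-butyl-4-methylpyridine (2.5 equiv), CH2Cl2, −20 → 40 °C; aq. NaHCO3
Reagents that add atoms: none
Why: Proposed new method: C4a, the beta carbon of the ring C enol ether O1–C8a=C4a, should attack malonyl dichloride (or the chlorocarbonylketene it forms with the base), and the O1-stabilised oxocarbenium ion then loses the C4a proton to give acyl chloride 11. Enolisation of 11 toward C8, the gamma position conjugated with both the C4 and the new C5 carbonyl group, gives a dienol ether whose C8 terminus closes ring A on the second acyl chloride by 6-exo-trig attack, or as the acylketene by 6π electrocyclisation, and the cyclohexadienone so formed tautomerises to the aromatic 5,7-diol. The closest known reaction type is the Effenberger cyclisation of malonyl dichloride with ketone enol ethers and silyl enol ethers to cyclohexane-1,3,5-triones and phloroglucinols, which has not been run on a vinylogous ester, a much weaker carbon nucleophile. No stereocentre is formed; C2 is a spectator provided the oxocarbenium ion is deprotonated before its benzylic C2–O1 bond can ionise, which low temperature and the hindered base should ensure. The step needs acylation at C4a and not at C3 or at the C4 oxygen, and closure through C8 and not through C3 or oxygen: with no strong base present C3 is never enolised, C4a is the only carbon that the O1 lone pair activates, and only closure at C8 ends in an aromatic ring, so that reversible O-acylation should drain into the phenol.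

Step 7
Reactants: 12 (S)-8-[3-(tert-butyldimethylsilyloxy)-3-methylbutyl]-5,7-dihydroxy-2-phenylchroman-4-one
Product: 13 (S)-8-[3-(tert-butyldimethylsilyloxy)-3-methylbutyl]-5-hydroxy-7-methoxy-2-phenylchroman-4-one
Conditions: MeOH, PPh3, DIAD, THF, 0 °C → rt
Reagents that add atoms: methanol, CO
Why: Mitsunobu etherification should alkylate only the free, acidic 7-hydroxyl because the 5-hydroxyl is held in a hydrogen bond to the C4 carbonyl, and its near-neutral conditions avoid the base-induced retro-oxa-Michael opening to the chalcone that would racemise C2.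

Step 8
Reactants: 13 (S)-8-[3-(tert-butyldimethylsilyloxy)-3-methylbutyl]-5-hydroxy-7-methoxy-2-phenylchroman-4-one
Product: 14 (S)-5-hydroxy-8-(3-hydroxy-3-methylbutyl)-7-methoxy-2-phenylchroman-4-one
Conditions: HF·pyridine, THF, 0 °C → rt
Reagents that add atoms: none
Why: Fluoride-driven cleavage of the tertiary silyl ether with HF·pyridine is a standard, base-free desilylation, so the 5-hydroxyflavanone should neither open nor epimerise, and with O7 methylated the freed tertiary alcohol has no phenol to cyclise onto.

**Compound list**

1 | ethyl hex-5-ynoate | C#CCCCC(=O)OCC | starting material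
2 | hept-6-yn-2-one (formed in the flask) | CC(=O)CCCC#C | intermediate
3 | 2-methylhept-6-yn-2-ol | C#CCCCC(C)(C)O | intermediate
4 | tert-butyldimethyl[(2-methylhept-6-yn-2-yl)oxy]silane | C#CCCCC(C)(C)O[Si](C)(C)C(C)(C)C | intermediate
5 | ethyl (S)-3-hydroxy-3-phenylpropanoate | CCOC(=O)C[C@H](O)c1ccccc1 | starting material
6 | (S)-3-hydroxy-N-methoxy-N-methyl-3-phenylpropanamide | CON(C)C(=O)C[C@H](O)c1ccccc1 | intermediate
7 | [6-(tert-butyldimethylsilyloxy)-6-methylhept-1-yn-1-yl]lithium (formed in the flask) | [Li]C#CCCCC(C)(C)O[Si](C)(C)C(C)(C)C | intermediate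
8 | (S)-9-(tert-butyldimethylsilyloxy)-1-hydroxy-9-methyl-1-phenyldec-4-yn-3-one | CC(C)(C)[Si](C)(C)OC(C)(C)CCCC#CC(=O)C[C@H](O)c1ccccc1 | intermediate
9 | (S)-6-[4-(tert-butyldimethylsilyloxy)-4-methylpentyl]-2-phenyl-2,3-dihydro-4H-pyran-4-one | O=C1C[C@@H](c2ccccc2)OC(CCCC(C)(C)O[Si](C)(C)C(C)(C)C)=C1 | intermediate
10 | malonyl dichloride | O=C(Cl)CC(=O)Cl | starting material
11 | 3-{(S)-6-[4-(tert-butyldimethylsilyloxy)-4-methylpentyl]-4-oxo-2-phenyl-3,4-dihydro-2H-pyran-5-yl}-3-oxopropanoyl chloride (formed in the flask) | O=C1C[C@@H](c2ccccc2)OC(CCCC(C)(C)O[Si](C)(C)C(C)(C)C)=C1C(=O)CC(=O)Cl | intermediate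
12 | (S)-8-[3-(tert-butyldimethylsilyloxy)-3-methylbutyl]-5,7-dihydroxy-2-phenylchroman-4-one | Oc1cc(O)c2c(c1CCC(C)(C)O[Si](C)(C)C(C)(C)C)O[C@H](c1ccccc1)CC2=O | intermediate
13 | (S)-8-[3-(tert-butyldimethylsilyloxy)-3-methylbutyl]-5-hydroxy-7-methoxy-2-phenylchroman-4-one | COc1cc(O)c2c(c1CCC(C)(C)O[Si](C)(C)C(C)(C)C)O[C@H](c1ccccc1)CC2=O | intermediate
14 | (S)-5-hydroxy-8-(3-hydroxy-3-methylbutyl)-7-methoxy-2-phenylchroman-4-one (CNP0160063.1) | COc1cc(O)c2c(c1CCC(C)(C)O)O[C@H](c1ccccc1)CC2=O | target

**Step count and risks**

Total steps: 8. Longest linear sequence: 7 steps (steps 1, 2, 4, 5, 6, 7, 8, from ethyl hex-5-ynoate).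

Steps most likely to fail:

1. Step 6 (Proposed new method). What may go wrong:
- C4a of the vinylogous ester may react so slowly that malonyl dichloride is consumed by ketene-type self-condensation.
- Acylation at the C4 oxygen, followed by closure through oxygen, may take over.
- Surplus reagent may acylate the product phenols.
- The C2–O1 bond may ionise in the oxocarbenium ion, eroding the configuration.

Fallback (known chemistry; sets out from 9, returns at 12): the C4 carbonyl, which is what deactivates the enol ether, is taken down to the alcohol level for the annulation. Luche reduction of 9 (NaBH4, CeCl3·7H2O, MeOH, −78 °C) should give mainly the cis allylic alcohol (2S,4S)-6-[4-(tert-butyldimethylsilyloxy)-4-methylpentyl]-2-phenyl-3,4-dihydro-2H-pyran-4-ol F1. The configuration at C4 is of no consequence, because this centre becomes a ketone again. TBSCl/imidazole (DMF) should then give the bis-silyl ether (2S,4S)-4-(tert-butyldimethylsilyloxy)-6-[4-(tert-butyldimethylsilyloxy)-4-methylpentyl]-2-phenyl-3,4-dihydro-2H-pyran F2. F2 is an ordinary ketone enol ether, the substrate class for which the Effenberger cyclisation with malonyl dichloride 10 is established. Under the conditions of step 6 it should give (2S,4S)-4-(tert-butyldimethylsilyloxy)-8-[3-(tert-butyldimethylsilyloxy)-3-methylbutyl]-2-phenylchroman-5,7-diol F3. TBAF buffered with AcOH (THF, 0 °C) should cleave the secondary benzylic silyl ether ahead of the tertiary one to give (2S,4S)-8-[3-(tert-butyldimethylsilyloxy)-3-methylbutyl]-2-phenylchroman-4,5,7-triol F4. DDQ (dioxane, rt), which oxidises para-hydroxybenzylic alcohols to aryl ketones, should restore the C4 carbonyl and rejoin the route at 12.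

2. Step 5. What may go wrong: loss of the benzylic hydroxyl by beta-elimination to the styryl ynone under the Lewis acid, or attack at the wrong alkyne carbon, in competition with 6-endo closure.

Fallback (sets out from 8, returns at 9): ring C is closed by addition–elimination through a vinylogous amide, with no metal present. Conjugate addition of Et2NH (EtOH, rt) to the ynone should give (S,E)-9-(tert-butyldimethylsilyloxy)-5-(diethylamino)-1-hydroxy-9-methyl-1-phenyldec-4-en-3-one F5; the alkene geometry is immaterial. Brief treatment with AcOH in THF should then let the hydroxyl add to the amine-bearing carbon and expel the amine, giving 9.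

3. Step 4. What may go wrong: retro-aldol fragmentation of the lithium beta-alkoxide to benzaldehyde, or sluggish addition to the doubly metallated amide that leaves material unconverted and wastes alkyne.

Fallback (sets out from 6, returns at 8): the hydroxyl is masked so that no alkoxide sits beta to the carbonyl. TESCl/imidazole (CH2Cl2) should give (S)-N-methoxy-N-methyl-3-phenyl-3-(triethylsilyloxy)propanamide F6. This needs only a slight excess of acetylide 7 (THF, −78 °C) to give (S)-9-(tert-butyldimethylsilyloxy)-9-methyl-1-phenyl-1-(triethylsilyloxy)dec-4-yn-3-one F7. AcOH/THF/H2O should remove the secondary triethylsilyl ether while the tertiary tert-butyldimethylsilyl ether stays, returning to 8.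

**Further compounds**

F1 | step 6 | (2S,4S)-6-[4-(tert-butyldimethylsilyloxy)-4-methylpentyl]-2-phenyl-3,4-dihydro-2H-pyran-4-ol | O[C@H]1C[C@@H](c2ccccc2)OC(CCCC(C)(C)O[Si](C)(C)C(C)(C)C)=C1
F2 | step 6 | (2S,4S)-4-(tert-butyldimethylsilyloxy)-6-[4-(tert-butyldimethylsilyloxy)-4-methylpentyl]-2-phenyl-3,4-dihydro-2H-pyran | CC(C)(C)[Si](C)(C)O[C@H]1C[C@@H](c2ccccc2)OC(CCCC(C)(C)O[Si](C)(C)C(C)(C)C)=C1
F3 | step 6 | (2S,4S)-4-(tert-butyldimethylsilyloxy)-8-[3-(tert-butyldimethylsilyloxy)-3-methylbutyl]-2-phenylchroman-5,7-diol | Oc1cc(O)c2c(c1CCC(C)(C)O[Si](C)(C)C(C)(C)C)O[C@H](c1ccccc1)C[C@@H]2O[Si](C)(C)C(C)(C)C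
F4 | step 6 | (2S,4S)-8-[3-(tert-butyldimethylsilyloxy)-3-methylbutyl]-2-phenylchroman-4,5,7-triol | Oc1cc(O)c2c(c1CCC(C)(C)O[Si](C)(C)C(C)(C)C)O[C@H](c1ccccc1)C[C@@H]2O
F5 | step 5 | (S,E)-9-(tert-butyldimethylsilyloxy)-5-(diethylamino)-1-hydroxy-9-methyl-1-phenyldec-4-en-3-one | CCN(CC)/C(CCCC(C)(C)O[Si](C)(C)C(C)(C)C)=C/C(=O)C[C@H](O)c1ccccc1
F6 | step 4 | (S)-N-methoxy-N-methyl-3-phenyl-3-(triethylsilyloxy)propanamide | CON(C)C(=O)C[C@H](O[Si](CC)(CC)CC)c1ccccc1
F7 | step 4 | (S)-9-(tert-butyldimethylsilyloxy)-9-methyl-1-phenyl-1-(triethylsilyloxy)dec-4-yn-3-one | CC(C)(C)[Si](C)(C)OC(C)(C)CCCC#CC(=O)C[C@H](O[Si](CC)(CC)CC)c1ccccc1
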